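**Retrosynthetic overview** (ring A = methoxy-bearing ring, ring B = 3-hydroxyphenyl ring of the ethano bridge, ring C = 4-hydroxyphenyl ring of the benzyl group)
- The target comes from the diaryl ketone that has C=O in place of the ring A–CH2–ring C methylene. The ketone is kept until the end because it alone distinguishes the two ring A oxygens, through chelation-controlled loss of the ortho O-methyl group.
- The ketone comes from Friedel–Crafts aroylation of a 3,5-dimethoxybibenzyl with a 4-acyloxybenzoyl chloride. The two open ring A positions next to the chain are equivalent, so there is no regiochemical choice.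
- The bibenzyl comes from a stilbene. The key disconnection cuts the central C–C bond into two aldehyde carbons. 3,5-Dimethoxybenzaldehyde has its polarity reversed as the free hydrazone (a benzyl-anion equivalent) and is joined to 3-(benzyloxy)benzaldehyde under ruthenium catalysis with loss of N2 and H2O.
- No ring is formed. Rings A, B and C are all bought as benzene derivatives, and the order of assembly is A + B, then C.

**Assumption:** the target SMILES has no stereocentre and no stereogenic double bond. The compound is achiral, so there is no enantiomer to select and no stereocontrol is needed.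

**Step 1**
Reactants: 1 3,5-dimethoxybenzaldehyde; 2 3-(benzyloxy)benzaldehyde
Product: 4 (E)-1-{2-[3-(benzyloxy)phenyl]ethenyl}-3,5-dimethoxybenzene, via 3,5-dimethoxybenzaldehyde hydrazone 3 (not isolated)
Conditions: 1 (1.3 equiv), N2H4·H2O (1.1 equiv per 1), THF, rt, 1 h, dried over Na2SO4; then 2, [Ru(p-cymene)Cl2]2 (1.5 mol %), dmpe [1,2-bis(dimethylphosphino)ethane] (3 mol %), KOtBu (0.5 equiv), CsF (0.75 equiv), THF, 45 °C, 16 h, under N2
Reagents that add atoms: hydrazine hydrate, NN.O (its nitrogen atoms stand only in intermediate 3 and leave as N2 before 4 is formed)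
Why: Condensation with hydrazine turns the electrophilic aldehyde carbon of 1 into a benzyl-anion equivalent (carbonyl umpolung through the free hydrazone 3), which on the [Ru(p-cymene)Cl2]2/dmpe catalyst adds through a six-membered ruthenium-bound transition state to the equally electrophilic aldehyde carbon of 2, after which Wolff–Kishner-type loss of N2 and KOtBu-promoted E1cB loss of hydroxide give the alkene (ruthenium-catalysed hydrazone-mediated reductive carbonyl–carbonyl cross-coupling), no stereocentre being formed and the E/Z ratio being irrelevant because step 2 saturates the double bond.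

**Step 2**
Reactants: 4 (E)-1-{2-[3-(benzyloxy)phenyl]ethenyl}-3,5-dimethoxybenzene
Product: 5 3-[2-(3,5-dimethoxyphenyl)ethyl]phenol
Conditions: H2 (1 atm), Pd/C (10 wt %), EtOH–EtOAc, rt, 12 h
Reagents that add atoms: none
Why: Heterogeneous catalytic hydrogenation saturates the stilbene double bond and hydrogenolyses the aryl benzyl ether in the same operation, while the methyl ethers are inert and no stereocentre is created.

**Step 3**
Reactants: 5 3-[2-(3,5-dimethoxyphenyl)ethyl]phenol; 6 4-acetoxybenzoyl chloride
Product: 10 (4-hydroxyphenyl){2-hydroxy-6-[2-(3-hydroxyphenyl)ethyl]-4-methoxyphenyl}methanone, via aryl ester 7 (not isolated), via dimethoxy ketone 8 (not isolated), via hydroxy ketone triester 9 (not isolated)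
Conditions: 6 (2.2 equiv), Et3N (1.2 equiv), CH2Cl2, 0 °C, 30 min; AlCl3 (9 equiv), 0 °C to rt, 6 h; ice/1 M HCl; crude, 2 M NaOH, MeOH–THF, rt, 2 h; HCl to pH 3, NaHCO3 wash
Reagents that add atoms: none
Why: Et3N-mediated O-aroylation first masks and deactivates ring B, the Friedel–Crafts acylation then goes to ring A at one of its two equivalent positions (ortho to the chain, ortho and para to the methoxy groups), AlCl3 held in the six-membered chelate between the new ketone and the neighbouring methoxy oxygen cleaves only that methyl ether (the acylation–demethylation known from the manufacture of 2-hydroxy-4-methoxybenzophenone from 1,3-dimethoxybenzene), and saponification finally frees the esterified phenols.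

**Step 4**
Reactants: 10 (4-hydroxyphenyl){2-hydroxy-6-[2-(3-hydroxyphenyl)ethyl]-4-methoxyphenyl}methanone
Product: 12 2-(4-hydroxybenzyl)-3-[2-(3-hydroxyphenyl)ethyl]-5-methoxyphenol (target), via benzhydrol 11 (not isolated)
Conditions: Et3SiH (4 equiv), CF3CO2H–CH2Cl2 (1:1), 0 °C to rt, 12 h; aq NaHCO3/MeOH work-up
Reagents that add atoms: none
Why: In this ionic hydrogenation (Kursanov–Parnes reduction) the acid protonates the electron-rich diaryl ketone, Et3SiH delivers hydride to give 11, which ionises at once to a cation stabilised by the ortho and para oxygen substituents and takes up a second hydride much faster than it can alkylate an arene, while the phenols, the methyl ether and the ethano bridge are inert and the transient stereocentre of 11 is erased.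

**Compound list**
1 | 3,5-dimethoxybenzaldehyde | COc1cc(C=O)cc(OC)c1 | starting material
2 | 3-(benzyloxy)benzaldehyde | O=Cc1cccc(OCc2ccccc2)c1 | starting material
3 | (E)-(3,5-dimethoxybenzylidene)hydrazine | COc1cc(/C=N/N)cc(OC)c1 | intermediate
4 | (E)-1-{2-[3-(benzyloxy)phenyl]ethenyl}-3,5-dimethoxybenzene | COc1cc(/C=C/c2cccc(OCc3ccccc3)c2)cc(OC)c1 | intermediate
5 | 3-[2-(3,5-dimethoxyphenyl)ethyl]phenol | COc1cc(CCc2cccc(O)c2)cc(OC)c1 | intermediate
6 | 4-acetoxybenzoyl chloride | CC(=O)Oc1ccc(C(=O)Cl)cc1 | starting material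
7 | 3-[2-(3,5-dimethoxyphenyl)ethyl]phenyl 4-acetoxybenzoate | COc1cc(CCc2cccc(OC(=O)c3ccc(OC(C)=O)cc3)c2)cc(OC)c1 | intermediate
8 | 3-{2-[2-(4-acetoxybenzoyl)-3,5-dimethoxyphenyl]ethyl}phenyl 4-acetoxybenzoate | COc1cc(OC)c(C(=O)c2ccc(OC(C)=O)cc2)c(CCc2cccc(OC(=O)c3ccc(OC(C)=O)cc3)c2)c1 | intermediate
9 | 3-{2-[2-(4-acetoxybenzoyl)-3-hydroxy-5-methoxyphenyl]ethyl}phenyl 4-acetoxybenzoate (aluminium chelate in the flask, drawn protonated) | COc1cc(O)c(C(=O)c2ccc(OC(C)=O)cc2)c(CCc2cccc(OC(=O)c3ccc(OC(C)=O)cc3)c2)c1 | intermediate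
10 | (4-hydroxyphenyl){2-hydroxy-6-[2-(3-hydroxyphenyl)ethyl]-4-methoxyphenyl}methanone | COc1cc(O)c(C(=O)c2ccc(O)cc2)c(CCc2cccc(O)c2)c1 | intermediate
11 | 2-[hydroxy(4-hydroxyphenyl)methyl]-3-[2-(3-hydroxyphenyl)ethyl]-5-methoxyphenol (racemic, transient) | COc1cc(O)c(C(O)c2ccc(O)cc2)c(CCc2cccc(O)c2)c1 | intermediate
12 | 2-(4-hydroxybenzyl)-3-[2-(3-hydroxyphenyl)ethyl]-5-methoxyphenol (IN1159, achiral) | COc1cc(O)c(Cc2ccc(O)cc2)c(CCc2cccc(O)c2)c1 | target

**Total step count:** 4.
**Longest linear sequence:** 4 (1 → 4 → 5 → 10 → 12).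

**Steps most likely to fail**

*Step 1.* Azine formation between 3 and 2, plain Wolff–Kishner reduction of 3, or scrambling by residual hydrazine could erode the cross-coupling.
- The fallback sets out from 1 and comes back at 5. It keeps the polarity reversal but uses a stoichiometric acyl-anion equivalent (Corey–Seebach).
- 1 is condensed with propane-1,3-dithiol (BF3·OEt2, CH2Cl2) to 2-(3,5-dimethoxyphenyl)-1,3-dithiane F1.
- F1 is deprotonated (n-BuLi, THF, −78 °C) to 2-lithio-2-(3,5-dimethoxyphenyl)-1,3-dithiane F2.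
- F2 is alkylated with commercial 3-(benzyloxy)benzyl bromide to 2-[3-(benzyloxy)benzyl]-2-(3,5-dimethoxyphenyl)-1,3-dithiane F3.
- F3 is desulfurised with Raney nickel (EtOH, reflux) to 1-(benzyloxy)-3-[2-(3,5-dimethoxyphenyl)ethyl]benzene F4.
- F4 is debenzylated with H2 and Pd/C to 5.

*Step 3.* There are three concerns: acetyl transfer from the aryl acetates under AlCl3, slow aroylation at the flanked ring A position, and incomplete or excessive demethylation of the twisted ketone.
- The fallback sets out from 5 and comes back at 12, so step 4 is no longer needed. It brings in the benzylic carbon as a formyl group and ring C as a nucleophile.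
- Vilsmeier–Haack formylation (POCl3, DMF, then aqueous NaOAc) gives 2-[2-(3-hydroxyphenyl)ethyl]-4,6-dimethoxybenzaldehyde F5.
- BCl3 (CH2Cl2, −10 °C to rt) removes only the methyl group ortho to the aldehyde and gives 2-hydroxy-6-[2-(3-hydroxyphenyl)ethyl]-4-methoxybenzaldehyde F6.
- Excess [4-(benzyloxy)phenyl]magnesium bromide (3.5 equiv, THF) gives 2-{[4-(benzyloxy)phenyl](hydroxy)methyl}-3-[2-(3-hydroxyphenyl)ethyl]-5-methoxyphenol F7.
- H2 with Pd/C (EtOH, trace AcOH) cleaves the doubly benzylic C–OH bond and the benzyl ether of F7 to give 12.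

*Step 4.* The hindered, hydrogen-bonded ketone may react slowly. The long-lived diarylmethyl cation could also alkylate ring B (closing a seven-membered ring) or another molecule.
- The fallback sets out from 10 and comes back at 12. It avoids cations by working in base.
- NaBH4 in refluxing 1 M aqueous NaOH reduces 10 to the same benzhydrol 11.
- The phenoxide of 11 expels hydroxide to give the quinone methide 4-({2-hydroxy-6-[2-(3-hydroxyphenyl)ethyl]-4-methoxyphenyl}methylidene)cyclohexa-2,5-dien-1-one F8.
- F8 is trapped by borohydride in a 1,6-hydride addition to give 12.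

**Further compounds**
F1 | step 1 | 2-(3,5-dimethoxyphenyl)-1,3-dithiane | COc1cc(C2SCCCS2)cc(OC)c1
F2 | step 1 | 2-lithio-2-(3,5-dimethoxyphenyl)-1,3-dithiane | [Li]C1(c2cc(OC)cc(OC)c2)SCCCS1
F3 | step 1 | 2-[3-(benzyloxy)benzyl]-2-(3,5-dimethoxyphenyl)-1,3-dithiane | COc1cc(C2(Cc3cccc(OCc4ccccc4)c3)SCCCS2)cc(OC)c1
F4 | step 1 | 1-(benzyloxy)-3-[2-(3,5-dimethoxyphenyl)ethyl]benzene | COc1cc(CCc2cccc(OCc3ccccc3)c2)cc(OC)c1
F5 | step 3 | 2-[2-(3-hydroxyphenyl)ethyl]-4,6-dimethoxybenzaldehyde | COc1cc(OC)c(C=O)c(CCc2cccc(O)c2)c1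
F6 | step 3 | 2-hydroxy-6-[2-(3-hydroxyphenyl)ethyl]-4-methoxybenzaldehyde | COc1cc(O)c(C=O)c(CCc2cccc(O)c2)c1
F7 | step 3 | 2-{[4-(benzyloxy)phenyl](hydroxy)methyl}-3-[2-(3-hydroxyphenyl)ethyl]-5-methoxyphenol (racemic) | COc1cc(O)c(C(O)c2ccc(OCc3ccccc3)cc2)c(CCc2cccc(O)c2)c1
F8 | step 4 | 4-({2-hydroxy-6-[2-(3-hydroxyphenyl)ethyl]-4-methoxyphenyl}methylidene)cyclohexa-2,5-dien-1-one | COc1cc(O)c(C=C2C=CC(=O)C=C2)c(CCc2cccc(O)c2)c1
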